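- The vessel was stirred at constant volume and held isothermal. Substrate, reagent and catalyst made product in it, and I wanted to know what slow addition cost against adding everything at the start.

| setting | Thursday's | Friday's | Wednesday's | epsilon | alpha | theta | eta |
|---|---|---|---|---|---|---|---|
| substrate | 0.29 M | 0.29 M | 0.29 M | 0.29 M (fed, over 20 h) | 0.29 M | 0.29 M | 0.29 M (in portions, 3, over 20 h) |
| reagent | 0.435 M | 0.435 M | 0.435 M | 0.435 M | 0.435 M | 0.435 M (fed, over 20 h) | 0.435 M |
| catalyst | 0.29 mM | 0.14 mM | 0.58 mM | 0.29 mM | 0.29 mM | 0.29 mM | 0.29 mM |
| remark | run made earlier | run made earlier | run made earlier | all else is in the flask from the start; the feed brings no volume worth counting | everything together at the start | all else is in the flask from the start; the feed brings no volume worth counting | first portion at the start, last at 20 h |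
| time |  |  |  | 25 h | 25 h | 25 h | 25 h |

- Thursday's (time / h: product / %, substrate / %): 2.00: 4.5, 97.2; 3.00: 5.8, 95.6; 5.00: 6.2, 90.7; 8.00: 13.2, 85.5; 10.0: 15.7, 83.0; 15.0: 19.4, 78.7; 25.0: 30.5, 68.9
- Friday's (time / h: product / %, substrate / %): 3.00: 3.4, 97.3; 6.00: 6.2, 96.7; 8.00: 7.4, 92.3; 12.0: 6.5, 89.4; 15.0: 12.9, 87.1; 20.0: 13.7, 86.5
- Wednesday's (time / h: product / %, substrate / %): 1.50: 6.6, 95.3; 2.50: 10.4, 90.4; 4.00: 12.7, 86.6; 6.00: 18.6, 83.8; 8.00: 22.3, 79.0; 12.0: 29.7, 70.0; 20.0: 41.7, 58.8

(each reading ± 1 percentage point)

- a reading or a percentage of product counts all its forms, free or not

- the flask with the highest amount of product, in percent of the substrate charged ("all alike" if they lie within 1.5 percentage points) (epsilon / alpha / theta / eta / all alike)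
- final product, as a percentage of the substrate charged, in epsilon
- final product, as a percentage of the substrate charged, in alpha
- final product, as a percentage of the substrate charged, in theta
- final product, as a percentage of the substrate charged, in eta

- Thursday's, Friday's and Wednesday's runs differed in catalyst. Wednesday's, with twice Thursday's catalyst, read 29.7% product at 12.0 h, and Thursday's read 30.5% at 25.0 h. So I took the rate as proportional to catalyst: a concentration multiplying the rate sets the speed of the flask's clock.
- Substrate and reagent were never varied apart, so first order in each was my assumption, not a reading. A fed species then runs the clock at f, the fraction of its charge added so far; f ignores what has reacted, a correction I left out.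
- In epsilon and theta, f rises steadily over 20 h, so the clock loses half the feed time and shows 15.0 h. I carried this effective time τ, the integral of f over the run.
- In eta, f stood at 0.333 for 10.0 h, at 0.667 for 10.0 h, then at full charge for 5.00 h. That gives τ = 15.0 h, the same as the steady feeds. Alpha keeps τ = 25 h, longer than any fed flask.
- Thursday's run at 15.0 h read 19.4% product and 78.7% substrate. The mean of product and substrate lost gave 20.3%, my figure for the fed flasks, with alpha at 30.5%.
- The forecast, higher than my reckoning for the fed flasks, gave 25% for epsilon, 30.5% for alpha, 26% for theta and 25.5% for eta, with alpha highest, on the ground that “slow feeds keep concentrations low early on, so they lose some conversion, and inhibition dampens the difference”.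
- The flasks gave 20.7% in epsilon, 30.2% in alpha, 20.8% in theta and 20.4% in eta, so alpha stood highest.

    substrate + reagent + catalyst → catalyst + product (k = 0.0420 L² mol⁻² s⁻¹)
    catalyst + product ⇌ idle complex (K = 4.00 L mol⁻¹, k = 0.00110 L mol⁻¹ s⁻¹)

- In alpha, the exchange of catalyst and free product with idle complex (product inhibition, in the usual term) relaxed with a half-life of 0.518 h, far shorter than the 25 h run, while free product's forward half-life by that step was 34 d, far longer. At the end, alpha held 25.5% of its catalyst as idle complex beside 30.2% product.
- A neighbouring flask, alpha with 0.0012 M catalyst, had no feed, so its τ was 25 h against 15.0 h in the fed flasks; scaled by catalyst, that τ came to 103 h on Thursday's clock, later than the 40.0 h of Wednesday's last reading, so I expected more product than that reading's 41.7%. The neighbouring flask gave 63.5%, more than that reading, with 36.5% substrate left.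

The numbers in the tables stem from a simulated flask with constants of no real substance, and the scatter is random.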